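All runs stem from a simulated flask from invented constants; noise was put on by code.

At early times the dawn run, the flask asked about, makes product fast, 38.8 % of the starting material by 12.0 min; then it stalls, and its last two readings differ by 1.2 percentage points at a scatter of 1 point.

| flask | starting material | partner | capture agent | free catalyst | temperature | remark | time |
|---|---|---|---|---|---|---|---|
| dawn | 0.26 M | 0.182 M | 0.026 M | 5.2 mM | 80 °C | the very flask that is asked about, followed so far |  |
| dusk | 0.26 M | 0.182 M | 0.026 M | 5.2 mM | 75 °C | run made earlier |  |
| flask | 0.26 M | 0.182 M | 0.0260 M | 5.2 mM | 80 °C |  | 3.0 h |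

| run | time / min | product / % |
|---|---|---|
| dawn | 12.0 | 38.8 |
| dawn | 20.0 | 48.3 |
| dawn | 25.0 | 52.3 |
| dawn | 40.0 | 54.9 |
| dawn | 60.0 | 59.7 |
| dawn | 90.0 | 59.0 |
| dawn | 150 | 60.2 |
| dusk | 12.0 | 29.1 |
| dusk | 20.0 | 37.9 |
| dusk | 25.0 | 42.5 |
| dusk | 40.0 | 47.8 |
| dusk | 60.0 | 50.2 |
| dusk | 90.0 | 50.2 |
| dusk | 150 | 51.2 |

(readings scatter by 1 percentage point)

- product taken out counts as made
- steps under discussion: partner + free catalyst -> catalyst intermediate A; catalyst intermediate A -> catalyst intermediate B; catalyst intermediate B -> by-product + catalyst intermediate C; starting material + catalyst intermediate C -> catalyst intermediate D; catalyst intermediate D <-> catalyst intermediate E; catalyst intermediate E -> free catalyst + product; capture agent + catalyst intermediate B -> trapped intermediate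
- additions bring no volume worth counting

- Thursday's: change nothing and wait 6.0 h more
- Friday's: at 3.0 h take out 90 % of the product then present, then wait 6.0 h
- Sunday's: at 3.0 h add partner, 50.0 % of the amount charged, then wait 6.0 h
- Saturday's: at 3.0 h raise the temperature by 15 K, then wait 6.0 h
- Tuesday's: at 3.0 h add free catalyst, 100 % of the amount charged, then wait 6.0 h

* product, in percent of the starting material first charged, at 3.0 h
* what to do for the largest gain in product; "none" if nothing gains more than 2 percentage points (Thursday's / Friday's / Sunday's / Saturday's / Tuesday's / none)
* product present, with what was taken out counted in, in percent of the starting material first charged, after Friday's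
* product present, with what was taken out counted in, in percent of the starting material first charged, after Sunday's

Ines and Tom both read the dawn plateau as the mean of the last three readings, 59.6 %. They part on why it stands there.

Ines holds that partner is the limiting reagent. Its charge allows 70.0 % of the starting material, some goes astray, and in her view the flask stops with none left. So in her reckoning Sunday's, half a charge more, should lift product to 89.5 %.

Tom holds that the catalyst dies. Each round passes through catalyst intermediate B, which either goes on to catalyst intermediate C and later a product, or meets capture agent and leaves the round as trapped intermediate. Divide the rate of product by the rate of catalyst loss and time drops out. What remains is the turnover budget, the product one catalyst makes before it is lost (the turnover number), reckoned as the plateau fraction over the catalyst charge as a fraction of the starting charge, 2.00 %: 29.8. Trapping each catalyst would use 20.0 % of the capture agent. The dusk run gives 25.3, a budget that moves with temperature, while the partner limit is 70.0 % in both runs.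

Tom also presses the balance. Partner leaves by two paths, product and trapping, and counting both leaves 12.0 % of its charge at the plateau, worth 8.37 % of the starting charge.

My own reckoning follows Tom: 59.6 % at 3.0 h, and the same after Friday's and Sunday's. Tuesday's brings a fresh budget of 59.6 %, so its gain should stand near 8.37 %.

The forecast, on Tom's side, gives 59.8 % at 3.0 h, picks Tuesday's, and gives 60 % after Friday's and 60 % after Sunday's, on this ground: “A plateau that shifts with temperature points to the catalyst dying, not to a reagent running out”.

The flask gives 59.9 % at 3.0 h.

    partner + free catalyst → catalyst intermediate A (k = 1.90 M⁻¹ s⁻¹, Ea = 64.0 kJ mol⁻¹)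
    catalyst intermediate A → catalyst intermediate B (k = 0.349 s⁻¹, Ea = 80.0 kJ mol⁻¹)
    catalyst intermediate B → by-product + catalyst intermediate C (k = 0.323 s⁻¹, Ea = 100 kJ mol⁻¹)
    starting material + catalyst intermediate C → catalyst intermediate D (k = 1.84 M⁻¹ s⁻¹, Ea = 61.0 kJ mol⁻¹)
    catalyst intermediate D ⇌ catalyst intermediate E (K = 0.460, k = 0.144 s⁻¹, Ea = 96.0 kJ mol⁻¹, ΔH = 12.0 kJ mol⁻¹)
    catalyst intermediate E → free catalyst + product (k = 4.21 s⁻¹, Ea = 77.0 kJ mol⁻¹)
    capture agent + catalyst intermediate B → trapped intermediate (k = 0.463 M⁻¹ s⁻¹, Ea = 69.0 kJ mol⁻¹)
    (constants at 80 °C)

With what was taken out counted in, Friday's gives 59.9 %, Sunday's gives 59.9 %, and Tuesday's gains 7.9 points; 12 % of the partner's own charge stood in the flask at 180 min. Ines's view has its region in Tuesday's, whose gain stands beside the 8.37 % of the starting charge that the leftover partner was reckoned to be worth. In the neighbour flask with a free catalyst charge of 0.500 % of the starting charge, the budget of 29.8 reckons 14.9 % product, and that flask holds 13.8 %.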